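(The rate constants are assumed; what happens was integrated by code.)

**Time available.** The run lasts 3.0 min, and the solid electrophile, dissolving at its fastest, needs 2.17 min, so the margin is at most 0.830 min.

| flask | solid electrophile | nucleophile | time |
|---|---|---|---|
| south-east | 0.050 M | 2.60 equiv | 3.0 min |
| east | 0.050 M | 2.00 equiv | 3.0 min |
| north-west | 0.050 M | 3.40 equiv | 3.0 min |

    electrophile + nucleophile → acid set free + product (k1 = 0.717 M⁻¹ s⁻¹)
    solid electrophile ⇌ electrophile, rate k2*(cs2 - [electrophile]) while solid is left; crystals form when [electrophile] > cs2 (cs2 = 21 mM, k2 = 0.0183 s⁻¹)
    nucleophile + acid set free ⇌ protonated nucleophile, settled at all times (K3 = 3380 M⁻¹)

* part of the solid electrophile that has reacted (what has only dissolved counts as not reacted) at the end, south-east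
* part of the solid electrophile that has reacted (what has only dissolved counts as not reacted) at the end, east
* part of the solid electrophile that has reacted (what has only dissolved counts as not reacted) at the end, north-west
* what raising the equivalents of nucleophile from its lowest to its highest value here does to the part of the solid electrophile that has reacted (what has only dissolved counts as not reacted) (changes below 5 percentage points count as none) (no change / it rises / it falls)

- solid electrophile is a solid; its amount is given per volume of the solution
- at the start none of the solid electrophile is in solution
- what has only dissolved of solid electrophile counts as not reacted
- run time (south-east): 3.0 min

**Spare nucleophile.** South-east and east look nearly the same, 2.60 equiv against 2.00 equiv. In east the binding constant times the starting nucleophile is 338, and this means each reaction should cost two nucleophile, one reacting and one binding the acid set free. South-east therefore has 0.0300 M of spare nucleophile, the charge minus two for each solid electrophile charged, while east has 0 M. Free nucleophile is then close to the spare plus two for each solid electrophile charged and not yet reacted.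

**My reckoning.** You can treat what is unreacted as a correction to complete reaction. For the moment the last solid goes, I set the use of electrophile, with that free nucleophile, equal to its dissolving. The level that balances is 11.2 mM in east and 7.58 mM in south-east, which is lower. With no solid left, that level is the unreacted part, which reads as 77.6% reacted in east and 84.8% in south-east. I expect the south-east figure to be low, because the pseudo-first-order life of electrophile on the spare, 46.5 s, is shorter than the margin, so electrophile in south-east should keep falling once the solid is gone. North-west has 0.0700 M of spare, so I expect the part reacted to rise from east to north-west.

**The forecast.** It gives 92% (89% to 95%) for south-east, 83% (78% to 87%) for east and 97.5% (95% to 99%) for north-west, with the trend: it rises. Its grounds: “Each reaction event uses up two nucleophile (one reacts, one is protonated by the acid set free)”. Its south-east figure stands above mine, and its east figure above mine too.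

**The result.** South-east reaches 90.8%, east 79.1% and north-west 97.5%, so the trend is: it rises, by 18 percentage points. At 3.00 min south-east holds 0.0395 M of free nucleophile, close to its spare of 0.0300 M plus two for each electrophile left, and that electrophile is 9.16% of the solid electrophile charged. The neighbour of east charged with 5.00 equiv has a spare of 0.150 M, giving electrophile a life of 9.30 s. It ends at 99.9% reacted, with 60% of its nucleophile free, which is 0.150 M.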